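**Plan**

- Retrosynthesis: the two O-methyl bonds go last. The pyranone is then opened at O1–C8a, C4–C4a and O1–C2, leaving a benzyne across C4a–C8a of ring A and a linear C23 alk-2-ynoic acid.
- Enabling feature: C4a and C8a are neighbouring carbons of ring A that carry the acyl carbon C4 and the ring oxygen O1. C4a sits next to the oxygen-bearing C5 and C8a next to the methyl-bearing C8, so the aryne C4a≡C8a is polarised and should accept oxygen at C8a and carbon at C4a.
- Forward order: ring A is bought intact and converted in six steps into an ortho-silyl aryl triflate. The chain is joined by acetylide alkylation of 1-bromoicosane and carboxylation (two steps). The pyranone, the only ring made, closes in the aryne step, and BBr3 then frees both phenols.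
- Stereochemistry: the target has no stereocentre and no stereogenic double bond, so nothing needs to be controlled.

Key step: step 9

Assumption: the aryne insertion conditions established for aryl-substituted propiolic acids are taken to carry over to an alkyl-substituted alkynoic acid; the three starting materials are purchased.

**Route**

Step 1
Reactants: 1 2,4-dimethoxy-3-methylbenzaldehyde
Product: 2 1,3-dimethoxy-2,4-dimethylbenzene
Conditions: H2 (3 bar), 10% Pd/C, AcOH, cat. HCl, rt
Reagents that add atoms: none
Why: Catalytic hydrogenolysis of an electron-rich aryl aldehyde runs through the benzylic alcohol, whose C–O bond is cleaved easily on palladium under acid, so the formyl group should be reduced to methyl while ring and ethers stay intact.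

Step 2
Reactants: 2 1,3-dimethoxy-2,4-dimethylbenzene
Product: 3 2,4-dimethoxy-3,5-dimethylbenzaldehyde
Conditions: Cl2CHOCH3, TiCl4, CH2Cl2, −10 to 0 °C; then ice-cold 1 M HCl
Reagents that add atoms: dichloromethyl methyl ether, COC(Cl)Cl; water, O
Why: Rieche formylation (Friedel–Crafts type) should occur at the one ring position that is ortho to one methoxy group and para to the other, since the second free position is meta to both oxygens, and hydrolysis of the α-chloro ether on work-up releases the aldehyde.

Step 3
Reactants: 3 2,4-dimethoxy-3,5-dimethylbenzaldehyde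
Product: 5 2,4-dimethoxy-3,5-dimethylphenol, via 2,4-dimethoxy-3,5-dimethylphenyl formate 4 (not isolated)
Conditions: mCPBA, CH2Cl2, 0 °C to rt; aq. Na2S2O3/NaHCO3 wash; then K2CO3 (cat.), MeOH, rt
Reagents that add atoms: 3-chloroperoxybenzoic acid, O=C(OO)c1cccc(Cl)c1
Why: In this Baeyer–Villiger (Dakin-type) oxidation the electron-rich aryl group migrates in preference to hydrogen to give the aryl formate, which is methanolysed after the excess peracid has been destroyed so that the free phenol never meets the oxidant.

Step 4
Reactants: 5 2,4-dimethoxy-3,5-dimethylphenol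
Product: 6 2-bromo-4,6-dimethoxy-3,5-dimethylphenol
Conditions: NBS (1.0 equiv), CH2Cl2, −20 to 0 °C, dark
Reagents that add atoms: N-bromosuccinimide, O=C1CCC(=O)N1Br
Why: Electrophilic aromatic bromination can only take the single unsubstituted ring position, which lies ortho to the activating hydroxyl group, and anhydrous cold conditions with one equivalent of reagent should hold back oxidation of the ring.

Step 5
Reactants: 6 2-bromo-4,6-dimethoxy-3,5-dimethylphenol
Product: 7 (2-bromo-4,6-dimethoxy-3,5-dimethylphenoxy)trimethylsilane
Conditions: HN(SiMe3)2, THF, 70 °C; volatiles removed in vacuo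
Reagents that add atoms: hexamethyldisilazane, C[Si](C)(C)N[Si](C)(C)C
Why: O-silylation of a phenol by hexamethyldisilazane is driven by loss of ammonia and leaves a crude silyl ether that can be used after evaporation.

Step 6
Reactants: 7 (2-bromo-4,6-dimethoxy-3,5-dimethylphenoxy)trimethylsilane
Product: 10 2,4-dimethoxy-3,5-dimethyl-6-(trimethylsilyl)phenyl trifluoromethanesulfonate, via [3,5-dimethoxy-2,4-dimethyl-6-(trimethylsilyloxy)phenyl]lithium 8 (not isolated), via lithium 2,4-dimethoxy-3,5-dimethyl-6-(trimethylsilyl)phenoxide 9 (not isolated)
Conditions: n-BuLi, THF, −100 to −78 °C; then Tf2O, −100 to −78 °C; cold aq. NaHCO3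
Reagents that add atoms: trifluoromethanesulfonic anhydride, O=S(=O)(OS(=O)(=O)C(F)(F)F)C(F)(F)F
Why: Bromine–lithium exchange outpaces attack at silicon, the aryllithium then undergoes a retro-Brook 1,3-shift of silicon from oxygen to carbon driven by the stronger O–Li bond, and the resulting phenoxide is sulfonylated in the same flask by triflic anhydride.

Step 7
Reactants: 11 1-bromoicosane; 12 lithium acetylide–ethylenediamine complex (LiC≡CH·H2NCH2CH2NH2)
Product: 13 docos-1-yne
Conditions: DMSO/THF, 10 °C to rt
Reagents that add atoms: none
Why: SN2 alkylation of an acetylide by an unhindered primary bromide in a dipolar aprotic medium is the standard entry to long-chain terminal alkynes, and the tetrahydrofuran co-solvent keeps the C20 bromide in solution.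

Step 8
Reactants: 13 docos-1-yne
Product: 15 tricos-2-ynoic acid, via lithium docos-1-yn-1-ide 14 (not isolated)
Conditions: n-BuLi, THF, −20 to 0 °C; CO2 (g), −40 °C to rt; then 1 M HCl
Reagents that add atoms: carbon dioxide, O=C=O
Why: Deprotonation of the terminal alkyne followed by carboxylation of the lithium acetylide with carbon dioxide is a reliable route to alk-2-ynoic acids.

Step 9
Reactants: 10 2,4-dimethoxy-3,5-dimethyl-6-(trimethylsilyl)phenyl trifluoromethanesulfonate (1.5 equiv); 15 tricos-2-ynoic acid
Product: 18 2-icosyl-5,7-dimethoxy-6,8-dimethyl-4H-chromen-4-one, via 3,5-dimethoxy-4,6-dimethylbenzyne 16 (not isolated), via cesium 3,5-dimethoxy-2,4-dimethyl-6-(tricos-2-ynoyl)phenoxide 17 (not isolated)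
Conditions: CsF (5 equiv), THF, 125 °C, sealed tube
Reagents that add atoms: none
Why: CsF removes silicon from 10 with loss of triflate to give aryne 16 and converts 15 into its cesium carboxylate, whose oxygen adds to the aryne carbon beside the C-methyl group (future C8a); the aryl anion beside the methoxy group (future C4a) then attacks the ester carbonyl in a strained four-centre acyl shift from oxygen to carbon, giving ynone phenoxide 17. The phenoxide next adds to the β-carbon of the ynone (future C2) in a 6-endo-dig oxa-Michael closure, which forms the only new ring, and the vinyl anion at C3 is protonated by the bifluoride left from the acid. The closest known reaction type is the fluoride-induced insertion of arynes into the C–O bond of carboxylic acids, which gives ortho-hydroxyaryl ketones and, with arylpropiolic acids, flavones in one operation. No stereocentre is created. The selectivity required is oxygen attack at C8a and not at C4a, and it should be secured by the C5 methoxy group, whose inductive pull makes the remote aryne carbon the electrophilic one and stabilises the charge at C4a, while 6-endo over 5-exo closure is the normal course for an alkyl ynone and a phenoxide in an aprotic medium. Because the aryne is fully substituted, ring A offers no hydrogen for competing proton-transfer or ene-type paths.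

Step 10
Reactants: 18 2-icosyl-5,7-dimethoxy-6,8-dimethyl-4H-chromen-4-one
Product: 19 5,7-dihydroxy-2-icosyl-6,8-dimethyl-4H-chromen-4-one
Conditions: BBr3 (5 equiv), CH2Cl2, −78 °C to rt; then H2O
Reagents that add atoms: none
Why: Lewis-acid ether cleavage by BBr3 should remove the C5 methyl first through chelation to the C4 carbonyl and then the C7 methyl, whose oxygen is twisted out of conjugation by two flanking methyl groups and is therefore basic, while the pyranone and the alkyl chain are inert to the reagent.

**Compound list**

1 | 2,4-dimethoxy-3-methylbenzaldehyde | COc1ccc(C=O)c(OC)c1C | starting material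
2 | 1,3-dimethoxy-2,4-dimethylbenzene | COc1ccc(C)c(OC)c1C | intermediate
3 | 2,4-dimethoxy-3,5-dimethylbenzaldehyde | COc1c(C)c(OC)c(C)cc1C=O | intermediate
4 | 2,4-dimethoxy-3,5-dimethylphenyl formate | COc1c(C)c(OC)c(C)cc1OC=O | intermediate
5 | 2,4-dimethoxy-3,5-dimethylphenol | COc1c(C)c(OC)c(C)cc1O | intermediate
6 | 2-bromo-4,6-dimethoxy-3,5-dimethylphenol | COc1c(C)c(OC)c(C)c(Br)c1O | intermediate
7 | (2-bromo-4,6-dimethoxy-3,5-dimethylphenoxy)trimethylsilane | COc1c(C)c(OC)c(C)c(Br)c1O[Si](C)(C)C | intermediate
8 | [3,5-dimethoxy-2,4-dimethyl-6-(trimethylsilyloxy)phenyl]lithium | COc1c(C)c(OC)c(C)c([Li])c1O[Si](C)(C)C | intermediate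
9 | lithium 2,4-dimethoxy-3,5-dimethyl-6-(trimethylsilyl)phenoxide | COc1c(C)c(OC)c(C)c([Si](C)(C)C)c1[O-].[Li+] | intermediate
10 | 2,4-dimethoxy-3,5-dimethyl-6-(trimethylsilyl)phenyl trifluoromethanesulfonate | COc1c(C)c(OC)c(C)c([Si](C)(C)C)c1OS(=O)(=O)C(F)(F)F | intermediate
11 | 1-bromoicosane | CCCCCCCCCCCCCCCCCCCCBr | starting material
12 | lithium acetylide–ethylenediamine complex | [Li+].[C-]#C.NCCN | starting material
13 | docos-1-yne | CCCCCCCCCCCCCCCCCCCCC#C | intermediate
14 | lithium docos-1-yn-1-ide | CCCCCCCCCCCCCCCCCCCCC#C[Li] | intermediate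
15 | tricos-2-ynoic acid | CCCCCCCCCCCCCCCCCCCCC#CC(=O)O | intermediate
16 | 3,5-dimethoxy-4,6-dimethylbenzyne | COC1=C(C)C(OC)=C(C)C#C1 | intermediate
17 | cesium 3,5-dimethoxy-2,4-dimethyl-6-(tricos-2-ynoyl)phenoxide | CCCCCCCCCCCCCCCCCCCCC#CC(=O)c1c([O-])c(C)c(OC)c(C)c1OC.[Cs+] | intermediate
18 | 2-icosyl-5,7-dimethoxy-6,8-dimethyl-4H-chromen-4-one | CCCCCCCCCCCCCCCCCCCCc1cc(=O)c2c(OC)c(C)c(OC)c(C)c2o1 | intermediate
19 | 5,7-dihydroxy-2-icosyl-6,8-dimethyl-4H-chromen-4-one | CCCCCCCCCCCCCCCCCCCCc1cc(=O)c2c(O)c(C)c(O)c(C)c2o1 | target

**Step count and risks**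

Total step count: 10. Longest linear sequence: 8 steps (steps 1 to 6, then 9 and 10); the acid branch (steps 7 and 8) joins at step 9.

Steps most likely to fail:

1. Step 9. The cesium alkynoate may lose carbon dioxide at 125 °C before it meets the aryne, the ynone may be degraded by base before it cyclises, or the phenoxide may close through the 5-exo mode. The fallback sets out from 10 and separates aryne insertion from ring formation. Under the same CsF/THF conditions, 10 and acetic acid, the simplest known partner with nothing to decarboxylate or cyclise, should give 1-(2-hydroxy-4,6-dimethoxy-3,5-dimethylphenyl)ethan-1-one F1. Claisen condensation of its dianion (LiN(SiMe3)2, 3 equiv, THF, −78 °C to rt) with methyl henicosanoate should then give 1-(2-hydroxy-4,6-dimethoxy-3,5-dimethylphenyl)tricosane-1,3-dione F2. Cyclodehydration with catalytic H2SO4 in acetic acid at 80 °C closes the pyranone and returns to the route at 18.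

2. Step 6. The aryllithium, flanked by a methyl group, may be protonated, or the silyl shift may lag behind triflation, so that silicon is lost or ends on oxygen. The fallback sets out from 6 and replaces the intramolecular shift by an intermolecular trap. Double lithiation (n-BuLi, 2.2 equiv, THF, −78 °C) and quenching with excess Me3SiCl should give [2,4-dimethoxy-3,5-dimethyl-6-(trimethylsilyl)phenoxy]trimethylsilane F3. Brief methanolysis (K2CO3, MeOH, 0 °C) removes only the O-silyl group to leave 2,4-dimethoxy-3,5-dimethyl-6-(trimethylsilyl)phenol F4. This isolated phenol is triflated (Tf2O, pyridine, CH2Cl2, 0 °C) to return at 10.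

3. Step 4. The electron-rich para-methoxyphenol may be oxidised by the positive-bromine source (oxidative loss of the para methyl ether towards a quinone), or attacked at an already substituted carbon, instead of being substituted at the free position. The fallback sets out from 5 and avoids halogen altogether by carbamate-directed ortho-metalation. Isopropyl isocyanate with catalytic Et3N in CH2Cl2 should give 2,4-dimethoxy-3,5-dimethylphenyl propan-2-ylcarbamate F5. In-flask N-silylation (Me3SiOSO2CF3, TMEDA, Et2O), ortho-lithiation (n-BuLi, TMEDA, −78 °C) and Me3SiCl should give 2,4-dimethoxy-3,5-dimethyl-6-(trimethylsilyl)phenyl propan-2-ylcarbamate F6. Cleavage of the carbamate with DBU and Et2NH in MeCN at 40 °C, followed by PhN(SO2CF3)2 in the same flask, returns at 10 and bypasses 6 to 9.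

Further compounds
F1 | step 9 | 1-(2-hydroxy-4,6-dimethoxy-3,5-dimethylphenyl)ethan-1-one | CC(=O)c1c(O)c(C)c(OC)c(C)c1OC
F2 | step 9 | 1-(2-hydroxy-4,6-dimethoxy-3,5-dimethylphenyl)tricosane-1,3-dione | CCCCCCCCCCCCCCCCCCCCC(=O)CC(=O)c1c(O)c(C)c(OC)c(C)c1OC
F3 | step 6 | [2,4-dimethoxy-3,5-dimethyl-6-(trimethylsilyl)phenoxy]trimethylsilane | COc1c(C)c(OC)c(C)c([Si](C)(C)C)c1O[Si](C)(C)C
F4 | step 6 | 2,4-dimethoxy-3,5-dimethyl-6-(trimethylsilyl)phenol | COc1c(C)c(OC)c(C)c([Si](C)(C)C)c1O
F5 | step 4 | 2,4-dimethoxy-3,5-dimethylphenyl propan-2-ylcarbamate | COc1c(C)c(OC)c(C)cc1OC(=O)NC(C)C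
F6 | step 4 | 2,4-dimethoxy-3,5-dimethyl-6-(trimethylsilyl)phenyl propan-2-ylcarbamate | COc1c(C)c(OC)c(C)c([Si](C)(C)C)c1OC(=O)NC(C)C
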